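The readings stem from a simulated flask with constants of no real substance; scatter was added.

Time sorts these flasks into rungs, and the two earlier runs show where each rung lies. The reagent charge is the same in every flask, so I count target as a fraction of that charge.

the same everywhere: reagent 28.5 mM (fed, over 1.0 min)

| run | substrate | remark | time |
|---|---|---|---|
| green | 45 mM | run made earlier |  |
| teal | 84 mM | run made earlier |  |
| dusk | 30 mM |  | 6.0 min |
| winter | 50 mM |  | 6.0 min |
| dawn | 60 mM |  | 6.0 min |

- green (time / min: target / %, substrate / %): 1.00: 1.3, 16.1; 2.00: 6.8, 2.1; 3.00: 10.2, 0.8; 4.00: 13.8, 0; 5.00: 15.8, 0.5; 6.00: 18.3, 0.7
- teal (time / min: target / %, substrate / %): 1.00: 0.7, 20.5; 2.00: 2.6, 4.6; 3.00: 4.5, 1.1; 4.00: 5.6, 1.4; 5.00: 6.0, 0.5; 6.00: 7.2, 0.9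

(each reading ± 0.5 percentage points)

- a reading or a percentage of target counts all its forms, free or not
- the concentration of target that is asked is that of its free form alone
- "hardly changes" means that all values lie within two and a half points (for a concentration: within two and a half percent of the largest)

- [target] (only what is free in solution) at the end for dusk, winter, dawn, in this order
- how that number moves from the first to the last of them (hardly changes / falls all the way / rises all the way / falls, then rises / rises, then falls)

The first rung I can read is the loss of substrate. From the end of the feed to the next reading, I read a pseudo-first-order half-life: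

green: 0.340 min
teal: 0.464 min

Both are shorter than the feed of 1.0 min, but they are read after the feed has ended, so they tell how fast substrate goes then and not what consumes it. At 3.00 min, green reads 0.8% substrate and 10.2% target, which leaves 89.0% of its substrate in neither reading. Green's target reading goes on rising while its substrate reading stays near zero, so I take target to come from part of that unseen material, on a slower rung.

That rung is the quantity I carry. The late yield g, the fraction of the reagent charge that appears as target per minute from 3.00 min to 6.00 min, and its inverse, the clock, are:

green: g = 0.0426 /min, clock 23.5 min
teal: g = 0.0265 /min, clock 37.7 min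

Each clock is longer than the time asked, so I expect these flasks to stop short of their slow rung's end. Two runs give g at two loads, so I can't say from them how g moves below green.

The forecast gives 9 mM, 7.7 mM and 7.2 mM, so the number falls all the way: “Target therefore tracks the reagent-derived pool more than the substrate”.

The flasks give 6.85 mM, 7.55 mM and 7.15 mM, so the number rises, then falls.

    substrate → side product B (k = 0.0108 /s)
    substrate → side product A (k = 0.00794 /s)
    intermediate B → target (k = 0.0122 /s)
    reagent + target ⇌ idle adduct, settled at all times (K = 12.0 /M)
    substrate + reagent → intermediate A (k = 1.52 /M/s)
    reagent + intermediate A ⇌ intermediate B (K = 49.1 /M, k = 2.04 /M/s)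

For dusk, g is 0.0360 /min, a clock of 27.8 min. Part of what keeps dusk slow is the back reaction of intermediate B to reagent + intermediate A, acting together with the time given: without that back reaction dusk ends at 9.65 mM, and at 60.0 min it stands at 10.6 mM. For dawn, g is 0.0325 /min, a clock of 30.8 min, and without the same back reaction, again a part of the reason, its 7.15 mM becomes 11.0 mM.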